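**Retrosynthetic overview**
- The last bond made is C6(flavan)–C1(propyl): a stereoconvergent nickel-catalysed radical arylation joins a racemic 1,3-diarylpropan-1-ol (activated in the flask) to a flavan-6-ylzinc iodide and sets the (1R) centre; global desilylation follows.
- Both halves come from one lactone, 7-silyloxychroman-2-one (resorcinol + acrylic acid), opened by two different aryllithiums.
- Flavan half: ortho-lithiated 4-methoxyphenol silyl ether (from hydroquinone) opens the lactone; asymmetric transfer hydrogenation gives the (R)-carbinol; Mitsunobu closure inverts it to (2S); iodination at C6.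
- Diarylpropane half: 4-silyloxyphenyllithium (from 4-bromophenol) opens a second portion of the lactone, the freed phenoxide is methylated in the same flask, and the ketone is reduced to the racemic alcohol.
- Ring order: lactone ring first (later opened), then the pyran ring of the flavan; no ring is formed after that.

Abbreviations: TBS = tert-butyldimethylsilyl, TIPS = triisopropylsilyl, TBSO/TIPSO = the corresponding silyloxy groups.

Assumption: in step 12 the ligand enantiomer is chosen to deliver (1R); the catalyst alone controls this centre, and the sense is checked on the first run.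

**Step 1**
Reactants: 1 resorcinol; 2 acrylic acid
Product: 3 7-hydroxychroman-2-one
Conditions: Amberlyst-15, toluene, reflux (Dean–Stark), resorcinol in excess
Reagents that add atoms: none
Why: Acid-catalysed Friedel–Crafts conjugate addition of resorcinol C4 (para to one OH, ortho to the other) to acrylic acid, followed by lactonisation, gives the 7-hydroxy dihydrocoumarin.

**Step 2**
Reactants: 3 7-hydroxychroman-2-one
Product: 4 7-(TBSO)chroman-2-one
Conditions: TBSCl, imidazole, CH2Cl2, 0 °C to rt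
Reagents that add atoms: tert-butyldimethylsilyl chloride, CC(C)(C)[Si](C)(C)Cl
Why: Imidazole-mediated O-silylation masks the phenol, so that later only the oxygen released from the lactone is free.

**Step 3**
Reactants: 5 hydroquinone
Product: 6 4-methoxyphenol
Conditions: MeOH, H2SO4 (cat.), 1,4-benzoquinone (10 mol %), reflux
Reagents that add atoms: methanol, CO
Why: Quinone-mediated acid-catalysed monoetherification (methanol adds to the quinone carbonyl and hydroquinone reduces the hemiketal cation) stops at the monomethyl ether, which cannot re-enter this cycle.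

**Step 4**
Reactants: 6 4-methoxyphenol
Product: 7 (4-methoxyphenoxy)triisopropylsilane
Conditions: TIPSCl, imidazole, DMF, rt
Reagents that add atoms: triisopropylsilyl chloride, CC(C)[Si](Cl)(C(C)C)C(C)C
Why: O-silylation with a bulky, non-coordinating group leaves OMe as the only directing group for the next step.

**Step 5**
Reactants: 7 (4-methoxyphenoxy)triisopropylsilane; 4 7-(TBSO)chroman-2-one
Product: 9 3-[4-(TBSO)-2-hydroxyphenyl]-1-[2-methoxy-5-(TIPSO)phenyl]propan-1-one, via aryllithium 8 (not isolated)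
Conditions: n-BuLi, TMEDA, Et2O, 0 °C to rt; then added to 4, THF, −78 °C; AcOH quench
Reagents that add atoms: none
Why: Directed ortho-metalation next to OMe, then nucleophilic acyl substitution on the lactone; the tetrahedral lithium alkoxide persists at −78 °C, so only one aryl group adds and the ring opens to the 2-hydroxyphenyl ketone.

**Step 6**
Reactants: 9 3-[4-(TBSO)-2-hydroxyphenyl]-1-[2-methoxy-5-(TIPSO)phenyl]propan-1-one
Product: 10 (1R)-3-[4-(TBSO)-2-hydroxyphenyl]-1-[2-methoxy-5-(TIPSO)phenyl]propan-1-ol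
Conditions: RuCl(p-cymene)[(R,R)-TsDPEN] (2 mol %), HCO2H/Et3N (5:2), EtOAc, 35 °C
Reagents that add atoms: none
Why: Noyori asymmetric transfer hydrogenation of the aryl alkyl ketone; the (R,R)-catalyst gives the (R)-carbinol, as it does for acetophenone, and tolerates the free phenol.

**Step 7**
Reactants: 10 (1R)-3-[4-(TBSO)-2-hydroxyphenyl]-1-[2-methoxy-5-(TIPSO)phenyl]propan-1-ol
Product: 11 (2S)-7-(TBSO)-2-[2-methoxy-5-(TIPSO)phenyl]chroman
Conditions: PPh3, DIAD, THF, 0 °C to rt
Reagents that add atoms: none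
Why: Intramolecular Mitsunobu etherification; the phenol displaces the activated benzylic oxygen by SN2 with inversion, so the (R)-carbinol becomes the (2S)-flavan as the pyran ring closes.

**Step 8**
Reactants: 11 (2S)-7-(TBSO)-2-[2-methoxy-5-(TIPSO)phenyl]chroman
Product: 12 (2S)-7-(TBSO)-6-iodo-2-[2-methoxy-5-(TIPSO)phenyl]chroman
Conditions: NIS, TFA (cat.), MeCN, 0 °C
Reagents that add atoms: N-iodosuccinimide, O=C1CCC(=O)N1I
Why: Electrophilic aromatic iodination goes to C6 of ring A (para to the ring oxygen, ortho to the silyloxy group); C8 is crowded between two oxygens and ring B is only singly activated at each open position.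

**Step 9**
Reactants: 13 4-bromophenol
Product: 14 (4-bromophenoxy)(tert-butyl)dimethylsilane
Conditions: TBSCl, imidazole, DMF, rt
Reagents that add atoms: tert-butyldimethylsilyl chloride, CC(C)(C)[Si](C)(C)Cl
Why: O-silylation removes the acidic proton so the aryl bromide can be lithiated.

**Step 10**
Reactants: 14 (4-bromophenoxy)(tert-butyl)dimethylsilane; 4 7-(TBSO)chroman-2-one
Product: 17 3-[4-(TBSO)-2-methoxyphenyl]-1-[4-(TBSO)phenyl]propan-1-one, via aryllithium 15 (not isolated), via lithium phenoxide 16 (not isolated)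
Conditions: t-BuLi (2 equiv), THF, −78 °C; added to 4, −78 to 0 °C; then MeI, DMPU, 0 °C to rt
Reagents that add atoms: iodomethane, CI
Why: Bromine–lithium exchange, lactone opening by acyl substitution, then Williamson O-methylation of the lithium phenoxide released on warming; the methyl group therefore lands only on the oxygen ortho to the chain.

**Step 11**
Reactants: 17 3-[4-(TBSO)-2-methoxyphenyl]-1-[4-(TBSO)phenyl]propan-1-one
Product: 18 racemic 3-[4-(TBSO)-2-methoxyphenyl]-1-[4-(TBSO)phenyl]propan-1-ol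
Conditions: NaBH4, THF/MeOH, 0 °C
Reagents that add atoms: none
Why: Simple hydride reduction of the ketone; a racemate is sufficient because the next step is stereoconvergent.

**Step 12**
Reactants: 18 racemic 3-[4-(TBSO)-2-methoxyphenyl]-1-[4-(TBSO)phenyl]propan-1-ol; 12 (2S)-7-(TBSO)-6-iodo-2-[2-methoxy-5-(TIPSO)phenyl]chroman
Product: 22 (2S)-7-(TBSO)-6-{(1R)-3-[4-(TBSO)-2-methoxyphenyl]-1-[4-(TBSO)phenyl]propyl}-2-[2-methoxy-5-(TIPSO)phenyl]chroman, via benzylic mesylate 19 (not isolated), via benzylic iodide 20 (not isolated), via arylzinc iodide 21 (not isolated)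
Conditions: 12, Zn dust, LiCl, THF, 50 °C; separately 18, MsCl, Et3N, CH2Cl2, −30 °C; combined with LiI, NiBr2·diglyme (10 mol %), methylene-bridged bis(4,5-cis-diphenyloxazoline) ligand (13 mol %, the enantiomer that delivers the drawn configuration), CH2Cl2/THF, −45 °C
Reagents that add atoms: none
Why: Stereoconvergent nickel/bis(oxazoline)-catalysed Negishi arylation of a racemic benzylic electrophile: monovalent nickel abstracts iodine from 20 to give a planar benzylic radical, the chiral aryl–nickel complex captures it, and reductive elimination from trivalent nickel sets (1R) under catalyst control while the remote (2S) centre is untouched; any (1S) epimer is a diastereomer and is removed by chromatography.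

**Step 13**
Reactants: 22 (2S)-7-(TBSO)-6-{(1R)-3-[4-(TBSO)-2-methoxyphenyl]-1-[4-(TBSO)phenyl]propyl}-2-[2-methoxy-5-(TIPSO)phenyl]chroman
Product: 23 (2S)-6-[(1R)-1-(4-hydroxyphenyl)-3-(4-hydroxy-2-methoxyphenyl)propyl]-2-(5-hydroxy-2-methoxyphenyl)chroman-7-ol
Conditions: TBAF, AcOH, THF, 0 °C to rt, under N2
Reagents that add atoms: none
Why: Fluoride-induced desilylation removes the three aryl TBS ethers and the aryl TIPS ether in one operation; acetic acid buffering protects the electron-rich phenols, and neither stereocentre is acidic or ionisable under these conditions.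

**Compound list**
1 | resorcinol (benzene-1,3-diol) | Oc1cccc(O)c1 | starting material
2 | acrylic acid | C=CC(=O)O | starting material
3 | 7-hydroxychroman-2-one | O=C1CCc2ccc(O)cc2O1 | intermediate
4 | 7-(TBSO)chroman-2-one | O=C1CCc2ccc(O[Si](C)(C)C(C)(C)C)cc2O1 | intermediate
5 | hydroquinone (benzene-1,4-diol) | Oc1ccc(O)cc1 | starting material
6 | 4-methoxyphenol | COc1ccc(O)cc1 | intermediate
7 | (4-methoxyphenoxy)triisopropylsilane | COc1ccc(O[Si](C(C)C)(C(C)C)C(C)C)cc1 | intermediate
8 | [2-methoxy-5-(TIPSO)phenyl]lithium | COc1ccc(O[Si](C(C)C)(C(C)C)C(C)C)cc1[Li] | intermediate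
9 | 3-[4-(TBSO)-2-hydroxyphenyl]-1-[2-methoxy-5-(TIPSO)phenyl]propan-1-one | COc1ccc(O[Si](C(C)C)(C(C)C)C(C)C)cc1C(=O)CCc1ccc(O[Si](C)(C)C(C)(C)C)cc1O | intermediate
10 | (1R)-3-[4-(TBSO)-2-hydroxyphenyl]-1-[2-methoxy-5-(TIPSO)phenyl]propan-1-ol | COc1ccc(O[Si](C(C)C)(C(C)C)C(C)C)cc1[C@H](O)CCc1ccc(O[Si](C)(C)C(C)(C)C)cc1O | intermediate
11 | (2S)-7-(TBSO)-2-[2-methoxy-5-(TIPSO)phenyl]chroman | c1cc2c(cc1O[Si](C)(C)C(C)(C)C)O[C@H](c1cc(O[Si](C(C)C)(C(C)C)C(C)C)ccc1OC)CC2 | intermediate
12 | (2S)-7-(TBSO)-6-iodo-2-[2-methoxy-5-(TIPSO)phenyl]chroman | Ic1cc2c(cc1O[Si](C)(C)C(C)(C)C)O[C@H](c1cc(O[Si](C(C)C)(C(C)C)C(C)C)ccc1OC)CC2 | intermediate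
13 | 4-bromophenol | Oc1ccc(Br)cc1 | starting material
14 | (4-bromophenoxy)(tert-butyl)dimethylsilane | CC(C)(C)[Si](C)(C)Oc1ccc(Br)cc1 | intermediate
15 | [4-(TBSO)phenyl]lithium | CC(C)(C)[Si](C)(C)Oc1ccc([Li])cc1 | intermediate
16 | lithium 5-(TBSO)-2-{3-oxo-3-[4-(TBSO)phenyl]propyl}phenolate | [Li+].[O-]c1cc(O[Si](C)(C)C(C)(C)C)ccc1CCC(=O)c1ccc(O[Si](C)(C)C(C)(C)C)cc1 | intermediate
17 | 3-[4-(TBSO)-2-methoxyphenyl]-1-[4-(TBSO)phenyl]propan-1-one | COc1cc(O[Si](C)(C)C(C)(C)C)ccc1CCC(=O)c1ccc(O[Si](C)(C)C(C)(C)C)cc1 | intermediate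
18 | racemic 3-[4-(TBSO)-2-methoxyphenyl]-1-[4-(TBSO)phenyl]propan-1-ol | COc1cc(O[Si](C)(C)C(C)(C)C)ccc1CCC(O)c1ccc(O[Si](C)(C)C(C)(C)C)cc1 | intermediate
19 | racemic 3-[4-(TBSO)-2-methoxyphenyl]-1-[4-(TBSO)phenyl]propyl methanesulfonate | COc1cc(O[Si](C)(C)C(C)(C)C)ccc1CCC(OS(C)(=O)=O)c1ccc(O[Si](C)(C)C(C)(C)C)cc1 | intermediate
20 | racemic 1-iodo-3-[4-(TBSO)-2-methoxyphenyl]-1-[4-(TBSO)phenyl]propane | COc1cc(O[Si](C)(C)C(C)(C)C)ccc1CCC(I)c1ccc(O[Si](C)(C)C(C)(C)C)cc1 | intermediate
21 | {(2S)-7-(TBSO)-2-[2-methoxy-5-(TIPSO)phenyl]chroman-6-yl}zinc iodide | I[Zn]c1cc2c(cc1O[Si](C)(C)C(C)(C)C)O[C@H](c1cc(O[Si](C(C)C)(C(C)C)C(C)C)ccc1OC)CC2 | intermediate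
22 | (2S)-7-(TBSO)-6-{(1R)-3-[4-(TBSO)-2-methoxyphenyl]-1-[4-(TBSO)phenyl]propyl}-2-[2-methoxy-5-(TIPSO)phenyl]chroman | COc1cc(O[Si](C)(C)C(C)(C)C)ccc1CC[C@H](c1ccc(O[Si](C)(C)C(C)(C)C)cc1)c1cc2c(cc1O[Si](C)(C)C(C)(C)C)O[C@H](c1cc(O[Si](C(C)C)(C(C)C)C(C)C)ccc1OC)CC2 | intermediate
23 | (2S)-6-[(1R)-1-(4-hydroxyphenyl)-3-(4-hydroxy-2-methoxyphenyl)propyl]-2-(5-hydroxy-2-methoxyphenyl)chroman-7-ol | COc1cc(O)ccc1CC[C@H](c1ccc(O)cc1)c1cc2c(cc1O)O[C@H](c1cc(O)ccc1OC)CC2 | target

**Step count and risks**
Total step count: 13. Longest linear sequence: 8 steps (1, 2, 5, 6, 7, 8, 12, 13 from resorcinol; the hydroquinone branch 3, 4, 5, 6, 7, 8, 12, 13 is equally long).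

The three steps most likely to fail:

Step 12. The ortho-silyloxy arylzinc may transmetalate slowly or give low selectivity, and the electron-rich mesylate may ionise or eliminate to the styrene before it is intercepted. Fallback: setting out from 18, SOCl2 in CH2Cl2 at 0 °C gives the racemic benzylic chloride F1. F1 is used crude with iodide 12 in a nickel-catalysed enantioselective reductive cross-electrophile coupling (NiBr2·diglyme, 4-heptyl-BiOX, Mn powder, TMSCl, 1,4-dioxane, rt). Here the benzylic radical is formed by halogen abstraction and no organozinc is needed; the route is rejoined at 22.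

Step 7. The ortho-methoxybenzylic oxyphosphonium ion can leak through an SN1 path (loss of ee) or eliminate. Fallback: setting out from 9, p-TsOH in toluene (Dean–Stark) dehydrates the hydroxy ketone, through its cyclic hemiketal, to the 2-aryl-4H-chromene F2. Asymmetric hydrogenation of F2 with a cationic iridium phosphino-oxazoline catalyst, [Ir(cod)(PHOX)]BArF, under H2, with the ligand antipode chosen for (2S), sets C2 directly and rejoins the route at 11.

Step 10. Double addition of 15 to the lactone, or methylation of the hemiketal oxygen instead of the phenoxide, would lower the yield. Fallback: setting out from 4, MeNH(OMe)·HCl with AlMe3 in CH2Cl2 opens the lactone to the Weinreb amide phenol F3. MeI with K2CO3 in acetone gives the methyl ether F4, and addition of aryllithium 15 at −78 °C then delivers one aryl group only and rejoins the route at 17.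

**Further compounds**
F1 | step 12 | racemic 1-chloro-3-[4-(TBSO)-2-methoxyphenyl]-1-[4-(TBSO)phenyl]propane | COc1cc(O[Si](C)(C)C(C)(C)C)ccc1CCC(Cl)c1ccc(O[Si](C)(C)C(C)(C)C)cc1
F2 | step 7 | 7-(TBSO)-2-[2-methoxy-5-(TIPSO)phenyl]-4H-chromene | COc1ccc(O[Si](C(C)C)(C(C)C)C(C)C)cc1C1=CCc2ccc(O[Si](C)(C)C(C)(C)C)cc2O1
F3 | step 10 | 3-[4-(TBSO)-2-hydroxyphenyl]-N-methoxy-N-methylpropanamide | CON(C)C(=O)CCc1ccc(O[Si](C)(C)C(C)(C)C)cc1O
F4 | step 10 | 3-[4-(TBSO)-2-methoxyphenyl]-N-methoxy-N-methylpropanamide | CON(C)C(=O)CCc1ccc(O[Si](C)(C)C(C)(C)C)cc1OC
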